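| flask | E | D | Z | temperature | remark | time |
|---|---|---|---|---|---|---|
| autumn | 0.40 M (in portions, 3) | 0.80 M | 0.67 M | −45 °C | run made earlier; portions every 40 min |  |
| summer | 0.40 M (in portions, 3) | 0.80 M | 1.1 M | −10 °C | run made earlier; portions every 40 min |  |
| spring | 0.60 M (in portions, 3) | 0.80 M | 0.48 M | −45 °C | run made earlier; portions every 40 min |  |
| alpha | 0.40 M (in portions, 3) | 0.800 M | 0.480 M |  | at 20 °C throughout; the portions of E follow each other after 40 min, the first at the start | 1.0 h |
| delta | 0.40 M (in portions, 3) | 0.800 M | 0.480 M |  | at −40 °C until 50 min, from then on at 20 °C; the portions of E follow each other after 40 min, the first at the start | 4.0 h |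

autumn run (percent of the E charged)

| time / h | G / % | L / % | E / % |
|---|---|---|---|
| 0.417 | 16.7 | 0.7 | 17.4 |
| 1.33 | 44.9 | 1.2 | 20.3 |
| 2.00 | 68.0 | 0.5 | 31.2 |
| 3.00 | 80.5 | 2.2 | 18.0 |
| 5.00 | 85.6 | 5.5 | 8.0 |

summer run (percent of the E charged)

| time / min | G / % | L / % | E / % |
|---|---|---|---|
| 6.00 | 29.5 | 3.1 | 0 |
| 10.0 | 25.7 | 5.2 | 0.3 |
| 20.0 | 15.8 | 7.4 | 0 |
| 30.0 | 9.1 | 6.0 | 0 |
| 60.0 | 13.7 | 8.0 | 1.1 |

spring run (percent of the E charged)

| time / h | G / % | L / % | E / % |
|---|---|---|---|
| 0.417 | 11.8 | 0.1 | 22.3 |
| 1.33 | 35.2 | 0.1 | 32.9 |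
| 2.00 | 49.3 | 0 | 50.6 |
| 3.00 | 57.5 | 1.5 | 41.1 |
| 5.00 | 60.2 | 2.6 | 36.8 |

(scatter of a reading: 0.5 percentage points)

- percentages count the whole charge, also what has not yet gone in

- the flask that ends with the higher amount of G, in percent of the E charged, or "neither" when 2 percentage points or less lies between them (alpha / delta / neither)
- final G, as a percentage of the E charged, in alpha
- final G, as a percentage of the E charged, in delta

Slowness at low temperature exposes a second consumer of Z. In the spring run at −45 °C, Z was charged at 80.0% of E, yet at 5.00 h E still reads 36.8%, down 4.3 percentage points since 3.00 h. E has therefore lost 63.2% of its own charge, and Z amounting to about 16.8% of the E charge has leaked elsewhere, presumably to D. With c_D nearly steady, this leak is pseudo-first-order in c_Z. Taking a mean c_Z of 0.240 M gives a half-life read at −45 °C of about 8.25 h. The summer run shows a loss of G: with E read at 0%, G falls from 29.5% to 15.8% between 6.00 min and 20.0 min, while L rises.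

The forecast names alpha as the richer flask, with 4% in alpha and 1% in delta. It treats the fall of G as a decay that continues “unless Z exhaustion stops the decay”.

The reckoning here differs and rests on an assumption: each leaked Z removes one G, and each Z taken by E makes one G. Z is then the limiting reagent once the leak counts. The leak's half-life, read at −45 °C, is longer than the 50 min that delta spends cold at −40 °C, and that slightly warmer bath is reckoned not to close the gap, so the second portion should still meet Z. Between the warming to 20 °C and the third portion lie 30.0 min, so the half-life read at −45 °C must shrink by a factor of 16.5 to fit, and the forecast's 55 kJ/mol, borrowed here for the leak, is reckoned to do so amply. The third portion, entering 30.0 min after the warming, should stay E. Delta then ends at 13.3%. This figure, twice the share of E converted less the Z charge in percent of E, is the Z balance. Alpha, warm from the start, converts one portion, and its balance is negative, so it is reckoned at 0%.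

The simulation gives delta: alpha 0%, delta 13.3%.

    E + Z → G (k = 0.0817 L mol⁻¹ min⁻¹, Ea = 61.0 kJ mol⁻¹)
    Z + D → J (k = 0.00503 L mol⁻¹ min⁻¹, Ea = 53.0 kJ mol⁻¹)
    G + J → L (k = 0.00464 L mol⁻¹ min⁻¹, Ea = 53.0 kJ mol⁻¹)
    L → Q (k = 9.34 × 10⁻⁴ min⁻¹, Ea = 83.0 kJ mol⁻¹)
    (constants at −40 °C)

J is the leak's product. In delta, Z stands at 0% at 1.33 h, before the last portion, and E conversion ends at 66.7%, so the Z balance reads 13.3%. The drawn-out feeding of E is the main reason that alpha ends at 0%: with that taken away, alpha ends at 77.2%. The neighbour charged with 0.12 M of Z keeps 75.7% of its E, so its balance reads 18.7%, and it ends at 18.7%.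

(The earlier runs and the new flask were computed on assumed constants; the scatter is artificial.)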